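Tuesday's run slowed to a stop by 40.0 min, with reagent charged at half the starting material, and that stop is read here as reagent spent.

- Tuesday's: starting material 0.68 M; reagent 0.34 M; run made earlier
- flask: starting material 0.68 M; reagent 0.680 M; time 6.0 h

Tuesday's run (percent of the starting material charged)

| time / min | starting material / % | first product / % | bis adduct / % |
|---|---|---|---|
| 20.0 | 57.6 | 26.3 | 5.1 |
| 40.0 | 54.3 | 29.8 | 7.3 |
| 60.0 | 55.3 | 29.8 | 7.9 |
| 80.0 | 54.6 | 29.8 | 7.5 |
| 120 | 56.3 | 29.2 | 7.6 |

(standard deviation of a reading: 0.3 percentage points)

- a reading or a percentage of first product counts all its forms, free or not
- a reading of starting material is of its free form alone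

* amount of starting material at 6.0 h, in percent of the starting material charged
* amount of first product at 6.0 h, in percent of the starting material charged
* amount of bis adduct at 6.0 h, in percent of the starting material charged

Each starting material turned over carries one reagent and each bis adduct a second. So once reagent is spent, bis adduct minus unreacted starting material, free plus held, equals the reagent surplus, (c(reagent) − c(starting material)) / c(starting material). The surplus is 0% in the flask and −50.0% on Tuesday. Tuesday's last readings then imply 2.4 percentage points of starting material held unread.

In the flask, 6.0 h far exceeds 40.0 min, so reagent counts as spent. Taking the forecast's bis adduct and Tuesday's held amount, this reckoning puts free starting material in the flask near 24.6%, less than the forecast's 31%.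

The forecast gives 31% of starting material, 36% of first product and 27% of bis adduct: “The complex takes about 6”.

The flask gives 25.9% of starting material, 36.2% of first product and 26.5% of bis adduct, so starting material lies 5.1 points below the forecast.

    crystals ⇌ first product, rate k1*(cs1 - [first product]) while solid is left; crystals form when [first product] > cs1 (solubility = 11.0 mM, k = 0.00120 /s)
    first product → over-reaction product (k = 1.70 × 10⁻⁴ /s)
    starting material + first product ⇌ idle adduct, settled at all times (K = 2.60 /M)
    starting material + reagent → first product (k = 0.00220 /M/s)
    reagent + first product → bis adduct (k = 0.00420 /M/s)

With reagent at 0%, the flask's bis adduct less free starting material less surplus is 0.65 points, and the held starting material is 0.649%, the percentage of idle adduct counting each adduct as two. The neighbouring flask with 0.41 M of starting material keeps 5.29% of its reagent, and its surplus, corrected for that reagent and its free starting material, gives 58.1% against 58.2% of bis adduct. At 0.129 h, the flask's free dissolved first product went to bis adduct 9.3 times as fast as to over-reaction product. With reagent at 0.182% by 3.00 h, the flask's bis adduct still stands at 26.5% at 60.0 h, while over-reaction product reaches 46.9%.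

(The runs were computed for substances that don't exist; scatter was added.)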